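Assumption: the SMILES of CNP0102979.0 (taiwaniaflavone) has no stereocentre and no defined biaryl axis, so the compound is made as the single achiral constitution shown.

## Retrosynthetic overview

1. Target 14 ⇐ hexamethyl ether 13; all six O-methyl groups are removed last.
2. 13 ⇐ benzyl ketone 9 + 4-methoxybenzoyl chloride 10; the pyranone ring of the 3-aryl flavone unit is closed last (Baker–Venkataraman aroyl transfer, then cyclodehydration).
3. 9 ⇐ 7 by ortho-demethylation; the pyranone ring of the first flavone unit is closed from its 1,3-diketone.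
4. 7 ⇐ linchpin 4 + two equivalents of diazoketone 3. Key disconnection: the interflavone C3–C3' bond, made by joining a ketone alpha-carbon used as an enolonium equivalent (diazoketone) to the aryl carbon ortho to oxygen, delivered from boron. The same diazoketone also homologates the formyl group of 4 to the 1,3-diketone.
5. 3 ⇐ 2',4',6'-trimethoxyacetophenone 1 by diazo transfer.

## Route

Step 1
Reactants: 1 1-(2,4,6-trimethoxyphenyl)ethan-1-one
Product: 3 2-diazo-1-(2,4,6-trimethoxyphenyl)ethan-1-one, via trifluoroacetyl ketone 2 (not isolated)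
Conditions: LiN(SiMe3)2 (1.1 equiv), THF, −78 °C; CF3CO2CH2CF3 (1.2 equiv); aq. HCl quench; then MsN3 (1.5 equiv), Et3N (1.5 equiv), H2O (1 equiv), MeCN, 23 °C
Reagents that add atoms: methanesulfonyl azide, CS(=O)(=O)N=[N+]=[N-]
Why: Claisen-type trifluoroacetylation of the lithium enolate activates the acetyl methyl group for Regitz-type diazo transfer, and the adduct with the sulfonyl azide fragments with loss of the trifluoroacetyl group as the N-acylsulfonamide (Danheiser detrifluoroacetylative diazo transfer), the methyl group staying accessible despite the two ortho-methoxy groups.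

Step 2 (key step)
Reactants: 4 (5-formyl-2-methoxyphenyl)boronic acid; 3 2-diazo-1-(2,4,6-trimethoxyphenyl)ethan-1-one (2.4 equiv in two charges)
Product: 7 1-[4-methoxy-3-[2-oxo-2-(2,4,6-trimethoxyphenyl)ethyl]phenyl]-3-(2,4,6-trimethoxyphenyl)propane-1,3-dione, via boronic acid diketone 5 (not isolated), via arylboroxine 6 (not isolated)
Conditions: 3 (1.1 equiv), SnCl2 (10 mol %), ClCH2CH2Cl, 23 °C until N2 evolution stops; then distil off part of the solvent (azeotropic drying); 3 (1.3 equiv), iPr2NH (2 equiv), 80 °C; aq. work-up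
Reagents that add atoms: none
Why: Proposed new method: one diazoketone is used twice in one flask, first as a carbon nucleophile in a SnCl2-catalysed Roskamp-type homologation of the aryl aldehyde (addition to the activated C=O, then 1,2-hydride shift with loss of N2 gives the 1,3-diketone) and then as an enolonium (alpha-keto cation) equivalent toward the arylboroxine (the diazo carbon binds to boron, the aryl group migrates from boron to carbon with loss of N2, and protonolysis of the boron enolate gives the alpha-aryl ketone), so that the ketone alpha-carbon and the arene carbon ortho to the methoxy group, both nucleophilic by nature, are joined at a position fixed by boron; the closest known reactions are the SnCl2-catalysed 1,3-diketone synthesis from alpha-diazoketones plus aldehydes and the amine-promoted metal-free arylation of alpha-diazoketones by arylboroxines, and only their telescoping on one bifunctional arene is new.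

Step 3
Reactants: 7 1-[4-methoxy-3-[2-oxo-2-(2,4,6-trimethoxyphenyl)ethyl]phenyl]-3-(2,4,6-trimethoxyphenyl)propane-1,3-dione
Product: 9 2-[3-[2-(2-hydroxy-4,6-dimethoxyphenyl)-2-oxoethyl]-4-methoxyphenyl]-5,7-dimethoxy-4H-chromen-4-one, via bis-phenol diketone 8 (not isolated)
Conditions: BCl3 (6 equiv), CH2Cl2, −78 → 0 °C; H2O quench; then AcOH, conc. H2SO4 (cat.), 100 °C
Reagents that add atoms: none
Why: BCl3 binds each aryl ketone oxygen and cleaves only the methyl ether held in the six-membered chelate (chelation-controlled ortho-demethylation), after which the freed phenol of the 1,3-diketone adds to the distal carbonyl and loses water under acid (cyclodehydration to the chromone), while the benzyl ketone cannot close to a benzofuran because the ring B oxygen is still methylated.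

Step 4
Reactants: 9 2-[3-[2-(2-hydroxy-4,6-dimethoxyphenyl)-2-oxoethyl]-4-methoxyphenyl]-5,7-dimethoxy-4H-chromen-4-one; 10 4-methoxybenzoyl chloride
Product: 13 3-[5-(5,7-dimethoxy-4-oxo-4H-chromen-2-yl)-2-methoxyphenyl]-5,7-dimethoxy-2-(4-methoxyphenyl)-4H-chromen-4-one, via aryl ester 11 (not isolated), via aryl diketone 12 (not isolated)
Conditions: 10 (1.5 equiv), K2CO3 (4 equiv), acetone, reflux, 16 h; evaporate; AcOH, conc. H2SO4 (cat.), 100 °C
Reagents that add atoms: none
Why: O-aroylation of the phenol followed by base-induced intramolecular acyl transfer to the doubly activated methylene (Baker–Venkataraman rearrangement) gives the 2-aryl-1,3-diketone, which closes to the 2,3-diarylchromone by acid cyclodehydration, the ring B methyl ether blocking the competing benzofuran closure.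

Step 5
Reactants: 13 3-[5-(5,7-dimethoxy-4-oxo-4H-chromen-2-yl)-2-methoxyphenyl]-5,7-dimethoxy-2-(4-methoxyphenyl)-4H-chromen-4-one
Product: 14 3-[5-(5,7-dihydroxy-4-oxo-4H-chromen-2-yl)-2-hydroxyphenyl]-5,7-dihydroxy-2-(4-hydroxyphenyl)-4H-chromen-4-one (taiwaniaflavone)
Conditions: BBr3 (15 equiv), CH2Cl2, −78 → 40 °C, 24 h; H2O quench
Reagents that add atoms: none
Why: Excess BBr3 cleaves all six aryl methyl ethers by O–B coordination and bromide attack at methyl (Lewis-acid ether cleavage), the 5-methoxy groups first through chelation to the 4-carbonyl, and the biflavone core is inert to these conditions.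

## Compound list

1 | 1-(2,4,6-trimethoxyphenyl)ethan-1-one | CC(=O)c1c(OC)cc(OC)cc1OC | starting material
2 | 4,4,4-trifluoro-1-(2,4,6-trimethoxyphenyl)butane-1,3-dione | COc1cc(OC)c(C(=O)CC(=O)C(F)(F)F)c(OC)c1 | intermediate
3 | 2-diazo-1-(2,4,6-trimethoxyphenyl)ethan-1-one | COc1cc(OC)c(C(=O)C=[N+]=[N-])c(OC)c1 | intermediate
4 | (5-formyl-2-methoxyphenyl)boronic acid | COc1ccc(C=O)cc1B(O)O | starting material
5 | [2-methoxy-5-[3-oxo-3-(2,4,6-trimethoxyphenyl)propanoyl]phenyl]boronic acid | COc1ccc(C(=O)CC(=O)c2c(OC)cc(OC)cc2OC)cc1B(O)O | intermediate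
6 | 2,4,6-tris[2-methoxy-5-[3-oxo-3-(2,4,6-trimethoxyphenyl)propanoyl]phenyl]boroxine | COc1ccc(C(=O)CC(=O)c2c(OC)cc(OC)cc2OC)cc1B1OB(c2cc(C(=O)CC(=O)c3c(OC)cc(OC)cc3OC)ccc2OC)OB(c2cc(C(=O)CC(=O)c3c(OC)cc(OC)cc3OC)ccc2OC)O1 | intermediate
7 | 1-[4-methoxy-3-[2-oxo-2-(2,4,6-trimethoxyphenyl)ethyl]phenyl]-3-(2,4,6-trimethoxyphenyl)propane-1,3-dione | COc1ccc(C(=O)CC(=O)c2c(OC)cc(OC)cc2OC)cc1CC(=O)c1c(OC)cc(OC)cc1OC | intermediate
8 | 1-(2-hydroxy-4,6-dimethoxyphenyl)-3-[3-[2-(2-hydroxy-4,6-dimethoxyphenyl)-2-oxoethyl]-4-methoxyphenyl]propane-1,3-dione | COc1ccc(C(=O)CC(=O)c2c(O)cc(OC)cc2OC)cc1CC(=O)c1c(O)cc(OC)cc1OC | intermediate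
9 | 2-[3-[2-(2-hydroxy-4,6-dimethoxyphenyl)-2-oxoethyl]-4-methoxyphenyl]-5,7-dimethoxy-4H-chromen-4-one | COc1ccc(-c2cc(=O)c3c(OC)cc(OC)cc3o2)cc1CC(=O)c1c(O)cc(OC)cc1OC | intermediate
10 | 4-methoxybenzoyl chloride | COc1ccc(C(=O)Cl)cc1 | starting material
11 | 2-[2-[5-(5,7-dimethoxy-4-oxo-4H-chromen-2-yl)-2-methoxyphenyl]acetyl]-3,5-dimethoxyphenyl 4-methoxybenzoate | COc1ccc(C(=O)Oc2cc(OC)cc(OC)c2C(=O)Cc2cc(-c3cc(=O)c4c(OC)cc(OC)cc4o3)ccc2OC)cc1 | intermediate
12 | 2-[5-(5,7-dimethoxy-4-oxo-4H-chromen-2-yl)-2-methoxyphenyl]-1-(2-hydroxy-4,6-dimethoxyphenyl)-3-(4-methoxyphenyl)propane-1,3-dione | COc1ccc(C(=O)C(c2cc(-c3cc(=O)c4c(OC)cc(OC)cc4o3)ccc2OC)C(=O)c2c(O)cc(OC)cc2OC)cc1 | intermediate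
13 | 3-[5-(5,7-dimethoxy-4-oxo-4H-chromen-2-yl)-2-methoxyphenyl]-5,7-dimethoxy-2-(4-methoxyphenyl)-4H-chromen-4-one | COc1ccc(-c2oc3cc(OC)cc(OC)c3c(=O)c2-c2cc(-c3cc(=O)c4c(OC)cc(OC)cc4o3)ccc2OC)cc1 | intermediate
14 | 3-[5-(5,7-dihydroxy-4-oxo-4H-chromen-2-yl)-2-hydroxyphenyl]-5,7-dihydroxy-2-(4-hydroxyphenyl)-4H-chromen-4-one (taiwaniaflavone, CNP0102979.0) | O=c1cc(-c2ccc(O)c(-c3c(-c4ccc(O)cc4)oc4cc(O)cc(O)c4c3=O)c2)oc2cc(O)cc(O)c12 | target

## Step count and risks

Total step count: 5. Longest linear sequence: 5 steps (1 → 3 → 7 → 9 → 13 → 14); 4 and 10 enter as commercial materials.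

Steps most likely to fail:

Step 2. With the electron-rich aryl aldehyde, aryl migration can compete with the hydride shift in the homologation stage. The new 1,3-diketone can also bind to boron and slow the boron-to-carbon aryl transfer, and protodeboronation competes at 80 °C. The fallback sets out from 3 and comes back to the route at 7. Commercial [2-methoxy-5-(methoxycarbonyl)phenyl]boronic acid is dried in the flask to 2,4,6-tris[2-methoxy-5-(methoxycarbonyl)phenyl]boroxine F1 and treated with 3 and iPr2NH in ClCH2CH2Cl at 80 °C to give methyl 4-methoxy-3-[2-oxo-2-(2,4,6-trimethoxyphenyl)ethyl]benzoate F2. A crossed Claisen condensation of F2 with the lithium enolate of 1 (LiN(SiMe3)2, THF, −78 → 23 °C) then gives 7. This replaces the diazo/aldehyde homologation by an ester condensation in a separate operation and keeps aldehyde and diketone away from the aryl transfer, at the cost of one step.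

Step 3. The 1,3-diketone of 7 forms a BCl2 chelate that can slow or misdirect the ortho-demethylation, and a second ortho-methoxy group may be lost. The fallback sets out from 3 and comes back to the route at 8. Methyl 4-methoxy-3-[2-oxo-2-(2,4,6-trimethoxyphenyl)ethyl]benzoate F2, made as above, is demethylated with BCl3 (CH2Cl2, −78 → 0 °C) while it is still a simple aryl ketone, giving methyl 3-[2-(2-hydroxy-4,6-dimethoxyphenyl)-2-oxoethyl]-4-methoxybenzoate F3. Condensation of F3 with the dianion of commercial 1-(2-hydroxy-4,6-dimethoxyphenyl)ethan-1-one (LiN(SiMe3)2 in excess, THF) gives 8, which is cyclised with acid as in step 3. The free phenols are thus introduced without BCl3 ever meeting a 1,3-diketone.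

Step 4. O-aroylation may not be followed by clean acyl transfer to carbon, and the final closure builds a crowded tetrasubstituted C2=C3 bond. The fallback sets out from 9 and comes back to the route at 13. Condensation of 9 with 4-methoxybenzaldehyde (piperidine, EtOH, reflux; aldol condensation, then oxa-Michael ring closure) gives trans-3-[5-(5,7-dimethoxy-4-oxo-4H-chromen-2-yl)-2-methoxyphenyl]-5,7-dimethoxy-2-(4-methoxyphenyl)chroman-4-one F4 as the racemate. Dehydrogenation with DDQ (dioxane, reflux) removes both stereocentres and gives 13.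

## Further compounds

F1 | step 2 | 2,4,6-tris[2-methoxy-5-(methoxycarbonyl)phenyl]boroxine | COC(=O)c1ccc(OC)c(c1)B1OB(c2cc(C(=O)OC)ccc2OC)OB(c2cc(C(=O)OC)ccc2OC)O1
F2 | step 2 | methyl 4-methoxy-3-[2-oxo-2-(2,4,6-trimethoxyphenyl)ethyl]benzoate | COC(=O)c1ccc(OC)c(CC(=O)c2c(OC)cc(OC)cc2OC)c1
F3 | step 3 | methyl 3-[2-(2-hydroxy-4,6-dimethoxyphenyl)-2-oxoethyl]-4-methoxybenzoate | COC(=O)c1ccc(OC)c(CC(=O)c2c(O)cc(OC)cc2OC)c1
F4 | step 4 | trans-3-[5-(5,7-dimethoxy-4-oxo-4H-chromen-2-yl)-2-methoxyphenyl]-5,7-dimethoxy-2-(4-methoxyphenyl)chroman-4-one (racemic; one enantiomer written) | O=C1[C@H](c2cc(-c3cc(=O)c4c(OC)cc(OC)cc4o3)ccc2OC)[C@@H](c2ccc(OC)cc2)Oc2cc(OC)cc(OC)c12
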